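**Retrosynthetic overview**
- C12–O (last bond): enantioselective aerobic γ-hydroxylation of the planar fulvenolate of the 12-deoxy dienone 15; this sets 12R and the 7Z geometry.
- C7=C8: aldol condensation of bromoenone 8 with enal 11.
- Bromoenone 8: from 3-ethoxycyclopent-2-enone 1 by C2 bromination, α′-allylation with (Z)-octenyl bromide 4, and Stork–Danheiser reduction/transposition.
- Enal 11: cross-metathesis of methyl hex-5-enoate with crotonaldehyde.
- Rings: the only ring, the cyclopentenone, is bought as 1; no ring is formed.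

Assumption: the target is taken exactly as the given SMILES, methyl (5E,7Z,14Z)-(12R)-10-bromo-12-hydroxy-9-oxoprosta-5,7,10,14-tetraenoate (prostanoid numbering, C1 = ester carbon); 6–15 are racemic or diastereomer mixtures at centres erased by step 8 and are drawn without descriptors there; 15 is drawn as its major 7E isomer, and the minor 7Z isomer is carried along because both give anion 16.

**Step 1**
Reactants: 1 3-ethoxycyclopent-2-en-1-one
Product: 2 2-bromo-3-ethoxycyclopent-2-en-1-one
Conditions: NBS (1.05 equiv), CH2Cl2, 0 °C to rt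
Reagents that add atoms: N-bromosuccinimide, O=C1CCC(=O)N1Br
Why: Electrophilic bromination of the vinylogous ester at its nucleophilic C2 is fast and regiospecific.

**Step 2**
Reactants: 3 (2Z)-oct-2-en-1-ol
Product: 4 (2Z)-1-bromooct-2-ene
Conditions: PBr3 (0.4 equiv), pyridine (cat.), Et2O, −20 to 0 °C
Reagents that add atoms: phosphorus tribromide, BrP(Br)Br
Why: SN2 bromination of the primary allylic alcohol through its phosphite ester at low temperature keeps the Z-alkene and the primary position.

**Step 3**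
Reactants: 2 2-bromo-3-ethoxycyclopent-2-en-1-one; 4 (2Z)-1-bromooct-2-ene
Product: 6 2-bromo-3-ethoxy-5-[(2Z)-oct-2-en-1-yl]cyclopent-2-en-1-one (racemic), via lithium enolate 5 (not isolated)
Conditions: LiN(iPr)2 (commercial solution, 1.05 equiv), THF, −78 °C; then 4, DMPU, −78 to −20 °C
Reagents that add atoms: none
Why: Kinetic α′-deprotonation of the vinylogous ester and SN2 alkylation by the primary allylic bromide (Stork–Danheiser alkylation); the new C–H centre is racemic and is planarised in step 8.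

**Step 4**
Reactants: 6 2-bromo-3-ethoxy-5-[(2Z)-oct-2-en-1-yl]cyclopent-2-en-1-one
Product: 8 2-bromo-4-[(2Z)-oct-2-en-1-yl]cyclopent-2-en-1-one (racemic), via allylic alcohol 7 (not isolated)
Conditions: iBu2AlH (1.1 equiv), CH2Cl2, −78 °C; then 1 M HCl, THF, 0 °C to rt
Reagents that add atoms: water, O
Why: 1,2-Reduction followed by acid-mediated allylic ionisation and enol ether hydrolysis (Stork–Danheiser enone transposition) puts Br on the α-carbon and the octenyl chain on C4 of the new enone.

**Step 5**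
Reactants: 9 methyl hex-5-enoate; 10 (2E)-but-2-enal
Product: 11 methyl (5E)-7-oxohept-5-enoate
Conditions: second-generation Hoveyda–Grubbs catalyst RuCl2(H2IMes)(=CH-C6H4-2-OiPr) (H2IMes = 1,3-dimesitylimidazolidin-2-ylidene; 2 mol%), 10 (4 equiv), CH2Cl2, 40 °C
Reagents that add atoms: none
Why: Olefin cross-metathesis of a terminal alkene with crotonaldehyde gives the conjugated enal with high E-selectivity, driven by loss of propene.

**Step 6**
Reactants: 8 2-bromo-4-[(2Z)-oct-2-en-1-yl]cyclopent-2-en-1-one; 11 methyl (5E)-7-oxohept-5-enoate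
Product: 13 methyl (5E)-7-{3-bromo-2-oxo-5-[(2Z)-oct-2-en-1-yl]cyclopent-3-en-1-yl}-7-hydroxyhept-5-enoate (diastereomer mixture), via lithium dienolate 12 (not isolated)
Conditions: LiN(iPr)2 (1.05 equiv), THF, −78 °C (8 added slowly); then 11, −78 °C, 20 min; AcOH quench
Reagents that add atoms: none
Why: The kinetic α′-enolate undergoes aldol 1,2-addition to the aldehyde faster than it attacks the ester; the two new stereocentres are removed in step 7.

**Step 7**
Reactants: 13 methyl (5E)-7-{3-bromo-2-oxo-5-[(2Z)-oct-2-en-1-yl]cyclopent-3-en-1-yl}-7-hydroxyhept-5-enoate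
Product: 15 methyl (5E,7E)-7-{3-bromo-2-oxo-5-[(2Z)-oct-2-en-1-yl]cyclopent-3-en-1-ylidene}hept-5-enoate (racemic; 7E major), via allylic mesylate 14 (not isolated)
Conditions: MsCl (1.3 equiv), Et3N (3 equiv), DMAP (cat.), CH2Cl2, 0 °C to rt, Ar
Reagents that add atoms: none
Why: Mesylation followed by E1cB elimination through the ketone enolate gives the cross-conjugated trienone, and air is excluded because the C12–H is acidic.

**Step 8**
Reactants: 15 methyl (5E,7E)-7-{3-bromo-2-oxo-5-[(2Z)-oct-2-en-1-yl]cyclopent-3-en-1-ylidene}hept-5-enoate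
Product: 18 methyl (5E,7Z)-7-{(5R)-3-bromo-5-hydroxy-5-[(2Z)-oct-2-en-1-yl]-2-oxocyclopent-3-en-1-ylidene}hept-5-enoate (the target), via fulvenolate ion pair 16 (not isolated), via tertiary hydroperoxide 17 (not isolated)
Conditions: O-allyl-N-(9-anthracenylmethyl)cinchonidinium or -cinchoninium bromide (10 mol%, the pseudoenantiomer that leads to the 12R product), Cs2CO3 (0.5 equiv), toluene, Ar, 0 °C, 1 h; then O2 (1 atm), P(OEt)3 (1.5 equiv), −20 to 0 °C, dark
Reagents that add atoms: dioxygen, O=O
Why: Proposed new method: the C12–H of 15 is the only proton that is both γ to the ketone (through C10=C11) and allylic to the C7=C8–C5=C6 diene, so carbonate under solid–liquid phase transfer gives the planar, achiral 1-oxidofulvene ion pair 16, in which the in-plane C13 methylene pushes the C6 chain to the oxygen side (the lowered C7–C8 bond order lets both geometric isomers of 15 converge on the 7Z arrangement); O2 is then captured at C12, the only carbon whose oxygenation restores the cross-conjugated bromodienone (capture at C7 or C5 would create a cyclopentadienone, capture at C10 an unconjugated α-bromo ketone), on the face left open by the anthracenylmethyl-shielded cinchona cation to give (R)-hydroperoxide 17, which P(OEt)3 reduces at once to 18 before it can epoxidise the bromoenone; the closest known chemistry is chiral phase-transfer-catalysed aerobic α-hydroxylation of ketone enolates with O2/P(OEt)3 and racemic γ-hydroperoxidation of dienolates, neither of which has been shown for γ-selective, enantioselective hydroxylation of a cross-conjugated cyclopentadienolate.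

**Compound list**
1 | 3-ethoxycyclopent-2-en-1-one | CCOC1=CC(=O)CC1 | starting material
2 | 2-bromo-3-ethoxycyclopent-2-en-1-one | CCOC1=C(Br)C(=O)CC1 | intermediate
3 | (2Z)-oct-2-en-1-ol | CCCCC/C=C\CO | starting material
4 | (2Z)-1-bromooct-2-ene | CCCCC/C=C\CBr | intermediate
5 | lithium 5-bromo-4-ethoxycyclopenta-1,4-dien-1-olate (α′-enolate of 2) | CCOC1=C(Br)C([O-])=CC1.[Li+] | intermediate
6 | 2-bromo-3-ethoxy-5-[(2Z)-oct-2-en-1-yl]cyclopent-2-en-1-one (racemic) | CCCCC/C=C\CC1CC(OCC)=C(Br)C1=O | intermediate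
7 | 2-bromo-3-ethoxy-5-[(2Z)-oct-2-en-1-yl]cyclopent-2-en-1-ol (diastereomer mixture) | CCCCC/C=C\CC1CC(OCC)=C(Br)C1O | intermediate
8 | 2-bromo-4-[(2Z)-oct-2-en-1-yl]cyclopent-2-en-1-one (racemic) | CCCCC/C=C\CC1CC(=O)C(Br)=C1 | intermediate
9 | methyl hex-5-enoate | C=CCCCC(=O)OC | starting material
10 | (2E)-but-2-enal (crotonaldehyde) | C/C=C/C=O | starting material
11 | methyl (5E)-7-oxohept-5-enoate | O=C/C=C/CCCC(=O)OC | intermediate
12 | lithium 5-bromo-3-[(2Z)-oct-2-en-1-yl]cyclopenta-1,4-dien-1-olate (α′-enolate of 8) | CCCCC/C=C\CC1C=C(Br)C([O-])=C1.[Li+] | intermediate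
13 | methyl (5E)-7-{3-bromo-2-oxo-5-[(2Z)-oct-2-en-1-yl]cyclopent-3-en-1-yl}-7-hydroxyhept-5-enoate (diastereomer mixture) | CCCCC/C=C\CC1C=C(Br)C(=O)C1C(O)/C=C/CCCC(=O)OC | intermediate
14 | methyl (5E)-7-{3-bromo-2-oxo-5-[(2Z)-oct-2-en-1-yl]cyclopent-3-en-1-yl}-7-[(methylsulfonyl)oxy]hept-5-enoate | CCCCC/C=C\CC1C=C(Br)C(=O)C1C(OS(C)(=O)=O)/C=C/CCCC(=O)OC | intermediate
15 | methyl (5E,7E)-7-{3-bromo-2-oxo-5-[(2Z)-oct-2-en-1-yl]cyclopent-3-en-1-ylidene}hept-5-enoate (racemic; 7E major) | CCCCC/C=C\CC1C=C(Br)C(=O)/C1=C/C=C/CCCC(=O)OC | intermediate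
16 | O-allyl-N-(9-anthracenylmethyl)cinchonidinium or -cinchoninium 2-bromo-4-[(2Z)-oct-2-en-1-yl]-5-[(2E)-7-methoxy-7-oxohept-2-en-1-ylidene]cyclopenta-1,3-dien-1-olate (chain syn to O; cation drawn without its configuration) | CCCCC/C=C\CC1=CC(Br)=C([O-])/C1=C\C=C\CCCC(=O)OC.C=CC1C[N+]2(Cc3c4ccccc4cc4ccccc34)CCC1CC2C(c1ccnc2ccccc12)OCC=C | intermediate
17 | methyl (5E,7Z)-7-{(5R)-3-bromo-5-hydroperoxy-5-[(2Z)-oct-2-en-1-yl]-2-oxocyclopent-3-en-1-ylidene}hept-5-enoate | CCCCC/C=C\C[C@@]1(OO)C=C(Br)C(=O)/C1=C\C=C\CCCC(=O)OC | intermediate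
18 | methyl (5E,7Z)-7-{(5R)-3-bromo-5-hydroxy-5-[(2Z)-oct-2-en-1-yl]-2-oxocyclopent-3-en-1-ylidene}hept-5-enoate | CCCCC/C=C\C[C@@]1(O)C=C(Br)C(=O)/C1=C\C=C\CCCC(=O)OC | target

**Step count and risks**
Total steps: 8. Longest linear sequence: 6 (steps 1, 3, 4, 6, 7, 8).

Step 8 (the proposed new step) is the most likely to fail. The unknowns are the site of oxygen capture (C12 against C10), the level and sense of induction, and whether the anion equilibrates to the 7Z geometry before capture. One calibration run settles which pseudoenantiomeric salt is used. The fallback uses known chemistry and runs from 15 to 18. Compound 15 is deprotonated with KN(SiMe3)2 (THF, −78 to 0 °C, Ar) and O-silylated with TBSCl to give the tert-butyldimethylsilyl fulvenyl ether F1. Sensitised photooxygenation (O2, tetraphenylporphyrin, visible light, CH2Cl2, −78 °C) adds singlet oxygen across C9/C12 in a [4+2] cycloaddition to give the bridged endoperoxide F2. HF·pyridine collapses the silyl peroxyketal to the racemic tertiary hydroperoxide F3, and PPh3 reduces it to the racemic tertiary alcohol F4. Preparative HPLC on a chiral stationary phase separates 18 from its enantiomer F5.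

Step 6 can fail through γ-deprotonation of 8, Michael self-addition of the bromoenone, or attack on the ester. The fallback runs from 8 to 13 and replaces the lithium enolate by a Mukaiyama aldol. Soft enolisation of 8 (TMSOTf, Et3N, CH2Cl2, 0 °C) gives the trimethylsilyl dienol ether F6. This is used at once with 11 and BF3·OEt2 (CH2Cl2, −78 °C) and gives 13 on aqueous work-up.

Step 3 can fail because the enolate of the brominated vinylogous ester 2 is less well precedented than that of 1; over-alkylation or decomposition are the concerns. The fallback runs from 1 and 4 to 6 and reverses the order of events. Compound 1 is alkylated first (LiN(iPr)2, THF, −78 °C, then 4) to give the alkylated vinylogous ester F7. NBS (CH2Cl2, 0 °C) then brominates C2 selectively over the isolated Z-alkene to give 6.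

**Further compounds**
F1 | step 8 | methyl (5E,7Z)-7-{3-bromo-2-[(tert-butyldimethylsilyl)oxy]-5-[(2Z)-oct-2-en-1-yl]cyclopenta-2,4-dien-1-ylidene}hept-5-enoate | CCCCC/C=C\CC1=CC(Br)=C(O[Si](C)(C)C(C)(C)C)/C1=C\C=C\CCCC(=O)OC
F2 | step 8 | methyl (5E,7Z)-7-{5-bromo-4-[(tert-butyldimethylsilyl)oxy]-1-[(2Z)-oct-2-en-1-yl]-2,3-dioxabicyclo[2.2.1]hept-5-en-7-ylidene}hept-5-enoate (racemic) | CCCCC/C=C\CC12OOC(O[Si](C)(C)C(C)(C)C)(C(Br)=C1)/C2=C\C=C\CCCC(=O)OC
F3 | step 8 | methyl (5E,7Z)-7-{3-bromo-5-hydroperoxy-5-[(2Z)-oct-2-en-1-yl]-2-oxocyclopent-3-en-1-ylidene}hept-5-enoate (racemic) | CCCCC/C=C\CC1(OO)C=C(Br)C(=O)/C1=C\C=C\CCCC(=O)OC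
F4 | step 8 | methyl (5E,7Z)-7-{3-bromo-5-hydroxy-5-[(2Z)-oct-2-en-1-yl]-2-oxocyclopent-3-en-1-ylidene}hept-5-enoate (racemate of 18) | CCCCC/C=C\CC1(O)C=C(Br)C(=O)/C1=C\C=C\CCCC(=O)OC
F5 | step 8 | methyl (5E,7Z)-7-{(5S)-3-bromo-5-hydroxy-5-[(2Z)-oct-2-en-1-yl]-2-oxocyclopent-3-en-1-ylidene}hept-5-enoate (enantiomer of 18) | CCCCC/C=C\C[C@]1(O)C=C(Br)C(=O)/C1=C\C=C\CCCC(=O)OC
F6 | step 6 | 2-bromo-3-(trimethylsilyloxy)-5-[(2Z)-oct-2-en-1-yl]cyclopenta-1,3-diene | CCCCC/C=C\CC1C=C(Br)C(O[Si](C)(C)C)=C1
F7 | step 3 | 3-ethoxy-5-[(2Z)-oct-2-en-1-yl]cyclopent-2-en-1-one (racemic) | CCCCC/C=C\CC1CC(OCC)=CC1=O
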